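## Retrosynthetic overview

1. **Feature used.** In ring C (C10–C14) the bridgehead alkene C10=C14 is conjugated to C13=O. C9 is therefore the γ-carbon of a cyclopentenone, and the oxygen-bearing C8 sits next to it. The C8–C9 bond of the nine-membered ring B (C1, C2, C6–C12) is a vinylogous Claisen retron.
2. **Key cut, C8–C9.** A vinylogous Dieckmann closure of seco thioester 16 gives the bicyclo[6.2.1]undecene triketone 17. The anti-Bredt enone enters as a flat, unstrained cyclopentenone and is never made by elimination.
3. **C12–C1=C2.** A one-carbon staple (the orthoformate carbon) joins ring C enol silane 6 to ring A keto acetal 12. C12–OH comes from enolate oxidation anti to C11–OSiEt3, which gives the trans-diol.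
4. **Building blocks.** Ring C with C9, the isopropyl group and C11-Me comes from 4-methylpentan-2-one and butane-2,3-dione. Ring A is cyclopent-2-enone. C7, C7-Me and C8 come from a thiopropionate.
5. **Ring order.** C and A are made separately and B is closed last. The endgame adds C16 (methylenation, epoxide, methoxide), reduces C8 and removes the silyl groups.

Key step: step 10

Assumption: in steps 1 and 6 the catalyst antipode is the one that gives the drawn configuration, and the drawn C7 epimer is taken to be the thermodynamic one in the C8 ketones 17–20.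

## Route

Step 1
Reactants: 1 4-methylpentan-2-one; 2 butane-2,3-dione
Product: 3 (S)-3-hydroxy-3,7-dimethyloctane-2,5-dione
Conditions: proline (20 mol %), neat 1, 4 °C
Reagents that add atoms: none
Why: Proline enamine aldol reaction: the methyl-side enamine of 1 adds to one carbonyl of symmetric 2 through the acid-organised transition state, which sets C11.

Step 2
Reactants: 3 (S)-3-hydroxy-3,7-dimethyloctane-2,5-dione
Product: 4 (S)-4-hydroxy-2-isopropyl-3,4-dimethylcyclopent-2-en-1-one
Conditions: KOH (cat.), MeOH/H2O, 0 °C
Reagents that add atoms: none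
Why: Intramolecular aldol condensation of a 1,4-diketone: the C14 methylene attacks the acetyl carbonyl C10 and dehydration gives the tetrasubstituted enone as the thermodynamic regioisomer, while the low temperature should hold back retro-aldol at C11.

Step 3
Reactants: 4 (S)-4-hydroxy-2-isopropyl-3,4-dimethylcyclopent-2-en-1-one
Product: 5 the C11 triethylsilyl ether of 4
Conditions: TESOTf, 2,6-lutidine, CH2Cl2, −78 to 0 °C
Reagents that add atoms: triethylsilyl triflate CC[Si](CC)(CC)OS(=O)(=O)C(F)(F)F
Why: Silyl triflate silylation of a tertiary alcohol; the group later shields one face of C12.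

Step 4
Reactants: 5 the C11 triethylsilyl ether of 4
Product: 6 2-(trimethylsilyloxy)cyclopenta-1,3-diene of 5 (C12H=C13–OSiMe3)
Conditions: LDA, THF, −78 °C; TMSCl
Reagents that add atoms: chlorotrimethylsilane C[Si](C)(C)Cl
Why: Kinetic α′-deprotonation at C12 and O-silylation give the cross-conjugated enol silane, and the quaternary C11 blocks 1,5-hydrogen shifts in the cyclopentadiene.

Step 5
Reactants: 7 S-ethyl propanethioate
Product: 8 (Z)-1-(ethylsulfanyl)-1-(trimethylsilyloxy)prop-1-ene
Conditions: LDA, THF, −78 °C; TMSCl
Reagents that add atoms: chlorotrimethylsilane C[Si](C)(C)Cl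
Why: Kinetic enolisation of the thioester in THF followed by O-silylation gives the Z silyl ketene thioacetal.

Step 6
Reactants: 8 (Z)-silyl ketene thioacetal; 9 cyclopent-2-en-1-one; 10 trimethyl orthoformate
Product: 12 S-ethyl (2R)-2-[(1R,2R)-2-(dimethoxymethyl)-3-oxocyclopentyl]propanethioate, via enol silane 11 (not isolated)
Conditions: chiral oxazaborolidinium triflimide (10 mol %), CH2Cl2, −78 °C; then 10, BF3·OEt2, −78 °C
Reagents that add atoms: none
Why: Enantioselective Mukaiyama–Michael addition: the catalyst shields one face of the bound enone and sets C6, the open transition state of the Z ketene acetal sets C7, and the regiodefined enol silane 11 is then alkylated at C2 by the orthoformate cation (Mukaiyama acetal reaction) trans to the side chain.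

Step 7
Reactants: 6 ring C enol silane; 12 ring A keto acetal
Product: 14 (E)-enone with C12–C1H=C2 (C12–H, epimer mixture), via β-methoxy ketone 13 (not isolated)
Conditions: TMSOTf (10 mol %), CH2Cl2, −78 °C; then p-TsOH (cat.), CH2Cl2, rt
Reagents that add atoms: none
Why: Mukaiyama aldol-type coupling of the enol silane carbon C12 with the acetal-derived oxocarbenium ion C1, then acid-induced β-elimination of methanol to the E enone (C12 anti to C3=O); the C12 centre is erased in step 8.

Step 8
Reactants: 14 (E)-enone with C12–H
Product: 15 (12S)-C12 tertiary alcohol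
Conditions: KHMDS (1.05 equiv), THF, −78 °C; 2-(phenylsulfonyl)-3-phenyloxaziridine; AcOH
Reagents that add atoms: 2-(phenylsulfonyl)-3-phenyloxaziridine O=S(=O)(c1ccccc1)N1OC1c1ccccc1
Why: Enolate hydroxylation with an N-sulfonyloxaziridine: C12–H lies between C13=O and the vinylogous C3=O, attack at C12 keeps the C1=C2–C3=O conjugation and avoids a quaternary C2, and the oxidant approaches anti to C11–OSiEt3, which sets the trans-diol.

Step 9
Reactants: 15 (12S)-C12 tertiary alcohol
Product: 16 bis(triethylsilyl) ether, the seco thioester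
Conditions: TESOTf, 2,6-lutidine, CH2Cl2, 0 °C
Reagents that add atoms: triethylsilyl triflate CC[Si](CC)(CC)OS(=O)(=O)C(F)(F)F
Why: Silyl triflate silylation removes the acidic OH so that no α-ketol or retro-aldol pathway can start from a C12 alkoxide in step 10.

Step 10
Reactants: 16 seco thioester
Product: 17 bicyclo[6.2.1] triketone (C3, C8 and C13 ketones)
Conditions: KHMDS (3.5 equiv), THF, 1 mM, slow addition of 16, −78 to 0 °C; AcOH
Reagents that add atoms: none
Why: Proposed new method: excess KHMDS equilibrates the enolates of 16, and the extended dienolate from the C9 methyl (O–C13=C14–C10=C9) attacks the thioester carbonyl C8 through C9 and expels ethanethiolate; the vinylogous β-diketone formed is deprotonated at once, so this is the only irreversible exit. The closest known reaction types are the Dieckmann and macro-Claisen condensation of thioesters and the γ-acylation (vinylogous Claisen) of α-blocked dienolates. Ring B closes in a 9-(enolendo)-exo-trig mode, and this single bond converts the monocyclic enone into the bicyclo[6.2.1]undecene, whose bridgehead C10=C14 stays planar throughout. No new stereocentre forms: C6, C11 and C12 carry no acidic hydrogen, and the epimerisable C7 should settle as the thermodynamic epimer. The step needs γ(C9) selectivity over C14, C4 and C7: attack from C14 gives a non-enolisable β-diketone that reverts by retro-Claisen, attack from C4 would give a strained bicyclo[2.2.1] diketone that cannot enolise at its bridgehead, and the C7 enolate can at most collapse to a ketene that acylates C9 as well. The C1=C2 geometry (C12 cis to C6) holds both reacting ends on one side, and high dilution suppresses dimers.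

Step 11
Reactants: 17 bicyclo[6.2.1] triketone
Product: 18 C3 exocyclic methylene compound
Conditions: Ph3PCH3Br, KOt-Bu (3 equiv each), THF, 0 °C
Reagents that add atoms: methyltriphenylphosphonium bromide C[P+](c1ccccc1)(c1ccccc1)c1ccccc1.[Br-]
Why: Wittig methylenation: the first equivalent of ylide deprotonates C9 and masks C8 and C13 as the vinylogous diketonate, so only C3=O reacts.

Step 12
Reactants: 18 C3 exocyclic methylene compound
Product: 19 (3R)-C3/C16 spiro-epoxide
Conditions: mCPBA, NaHCO3, CH2Cl2, 0 °C
Reagents that add atoms: 3-chloroperbenzoic acid OOC(=O)c1cccc(Cl)c1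
Why: Prilezhaev epoxidation of the least hindered 1,1-disubstituted alkene, from the ring A face opposite the pseudo-axial C6–C7 bond, which sets C3.

Step 13
Reactants: 19 (3R)-spiro-epoxide
Product: 20 C3 tertiary alcohol with CH2OMe
Conditions: NaOMe (3 equiv), MeOH, 50 °C; AcOH
Reagents that add atoms: sodium methoxide C[O-].[Na+]
Why: SN2 epoxide opening at the primary C16 leaves the C3–O bond and its configuration untouched, while the C8/C13 system rests as its enolate and C7 can equilibrate to the drawn epimer.

Step 14
Reactants: 20 C8 ketone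
Product: 21 (8S)-alcohol
Conditions: NaBH4, MeOH/CH2Cl2, −78 °C
Reagents that add atoms: none
Why: Borohydride reduction of the only unhindered, unconjugated ketone (C13=O is conjugated and flanked by C12 and the isopropyl group), with hydride delivered from the outer face in the Felkin–Anh sense relative to C7.

Step 15
Reactants: 21 bis(triethylsilyl) ether
Product: 22 brassicicene M
Conditions: HF·pyridine, excess pyridine, THF, 0 °C to rt
Reagents that add atoms: none
Why: Buffered fluoride desilylation frees C11–OH and C12–OH without ionising the tertiary allylic C3–OH and without forming the C8 alkoxide that could start a vinylogous retro-aldol.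

## Compound list

1 | 4-methylpentan-2-one | CC(=O)CC(C)C | starting material
2 | butane-2,3-dione | CC(=O)C(C)=O | starting material
3 | (S)-3-hydroxy-3,7-dimethyloctane-2,5-dione | CC(=O)[C@@](CC(=O)CC(C)C)(C)O | intermediate
4 | (S)-4-hydroxy-2-isopropyl-3,4-dimethylcyclopent-2-en-1-one | C1C(=O)C(C(C)C)=C(C)[C@@]1(C)O | intermediate
5 | C11 triethylsilyl ether of 4 | C1C(=O)C(C(C)C)=C(C)[C@@]1(C)O[Si](CC)(CC)CC | intermediate
6 | ring C 2-(trimethylsilyloxy)cyclopentadiene | C1=C(O[Si](C)(C)C)C(C(C)C)=C(C)[C@@]1(C)O[Si](CC)(CC)CC | intermediate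
7 | S-ethyl propanethioate | CCC(=O)SCC | starting material
8 | (Z)-1-(ethylsulfanyl)-1-(trimethylsilyloxy)prop-1-ene | C/C=C(\SCC)O[Si](C)(C)C | intermediate
9 | cyclopent-2-en-1-one | O=C1C=CCC1 | starting material
10 | trimethyl orthoformate | COC(OC)OC | starting material
11 | Michael adduct enol silane (not isolated) | CCSC(=O)[C@H](C)[C@@H]1CCC(O[Si](C)(C)C)=C1 | intermediate
12 | ring A keto acetal | O=C1CC[C@@H]([C@@H](C)C(=O)SCC)[C@@H]1C(OC)OC | intermediate
13 | β-methoxy ketone, mixture at C1, C2, C12 (not isolated) | O=C1CC[C@@H]([C@@H](C)C(=O)SCC)C1C(OC)C1C(=O)C(C(C)C)=C(C)[C@@]1(C)O[Si](CC)(CC)CC | intermediate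
14 | (E)-enone, C12–H epimers | O=C1CC[C@@H]([C@@H](C)C(=O)SCC)/C1=C\C1C(=O)C(C(C)C)=C(C)[C@@]1(C)O[Si](CC)(CC)CC | intermediate
15 | (12S)-tertiary alcohol | O=C1CC[C@@H]([C@@H](C)C(=O)SCC)/C1=C\[C@@]1(O)C(=O)C(C(C)C)=C(C)[C@@]1(C)O[Si](CC)(CC)CC | intermediate
16 | seco thioester, bis-TES ether | O=C1CC[C@@H]([C@@H](C)C(=O)SCC)/C1=C\[C@@]1(O[Si](CC)(CC)CC)C(=O)C(C(C)C)=C(C)[C@@]1(C)O[Si](CC)(CC)CC | intermediate
17 | bicyclo[6.2.1] triketone | O=C1CC[C@@H]2/C1=C\[C@@]1(O[Si](CC)(CC)CC)C(=O)C(C(C)C)=C(CC(=O)[C@@H]2C)[C@@]1(C)O[Si](CC)(CC)CC | intermediate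
18 | C3 methylene compound | C=C1CC[C@@H]2/C1=C\[C@@]1(O[Si](CC)(CC)CC)C(=O)C(C(C)C)=C(CC(=O)[C@@H]2C)[C@@]1(C)O[Si](CC)(CC)CC | intermediate
19 | (3R)-spiro-epoxide | C1O[C@@]12CC[C@@H]3/C2=C\[C@@]2(O[Si](CC)(CC)CC)C(=O)C(C(C)C)=C(CC(=O)[C@@H]3C)[C@@]2(C)O[Si](CC)(CC)CC | intermediate
20 | C3 alcohol / C16 methyl ether, C8 ketone | COC[C@@]1(O)CC[C@@H]2/C1=C\[C@@]1(O[Si](CC)(CC)CC)C(=O)C(C(C)C)=C(CC(=O)[C@@H]2C)[C@@]1(C)O[Si](CC)(CC)CC | intermediate
21 | (8S)-alcohol, bis-TES ether | COC[C@@]1(O)CC[C@@H]2/C1=C\[C@@]1(O[Si](CC)(CC)CC)C(=O)C(C(C)C)=C(C[C@H](O)[C@@H]2C)[C@@]1(C)O[Si](CC)(CC)CC | intermediate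
22 | brassicicene M | COC[C@@]1(O)CC[C@@H]2/C1=C\[C@@]1(O)C(=O)C(C(C)C)=C(C[C@H](O)[C@@H]2C)[C@@]1(C)O | target

## Step count

Total step count: 15.
Longest linear sequence: 13 (steps 1–4 and 7–15).

## Steps most likely to fail

**1. Step 10 (Proposed new method).**
- What may go wrong: the nine-membered closure may lose to oligomerisation. The γ-dienolate may also be populated too little next to the C4 and C7 enolates.
- Fallback: it sets out from 16. A Fukuyama reduction (Et3SiH, Pd/C) gives the seco aldehyde F1. Complexation of the carbonyl groups with aluminium tris(2,6-diphenylphenoxide), followed by deprotonation of the C9 methyl with LiTMP, should trigger an intramolecular vinylogous aldol addition to the ring-closed C8 carbinol F2. Oxidation with Dess–Martin periodinane brings the sequence back to the route at 17.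

**2. Step 8.**
- What may go wrong: the delocalised anion may be oxidised at C2 instead of C12, or from the wrong face. It may also lose the C11 silyloxy group by β-elimination.
- Fallback: the C12 carbinol is made by C–C bond formation instead. The sequence sets out from 4 and 12.
  - A Riley oxidation of 4 (SeO2) gives the hydroxy 1,2-dione F3.
  - Acid hydrolysis of 12 gives the hydroxymethylene ketone F4, and triflation (Tf2O, hindered pyridine) gives the (E)-enol triflate F5.
  - A Nozaki–Hiyama–Kishi coupling of F5 with the activated C12 ketone of F3 should give the trans-diol F6. The chromium alkoxide of the free C11–OH is expected to deliver the alkenyl group to its own face.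
  - Double silylation with TESOTf comes back to the route at 16.

**3. Step 12.**
- What may go wrong: the peracid may attack C1=C2 or the enol form of the C8/C13 system, or the facial selectivity at C3 may be poor.
- Fallback: it sets out from 18. Osmium-catalysed dihydroxylation (OsO4, NMO) of the unhindered methylene from the same open face gives the C3,C16-diol F7. Selective methylation of the primary hydroxyl (Me3OBF4, proton sponge) comes back to the route at 20.

## Further compounds

F1 | step 10 | seco aldehyde | O=C1CC[C@@H]([C@@H](C)C=O)/C1=C\[C@@]1(O[Si](CC)(CC)CC)C(=O)C(C(C)C)=C(C)[C@@]1(C)O[Si](CC)(CC)CC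
F2 | step 10 | ring-closed C8 carbinol | O=C1CC[C@@H]2/C1=C\[C@@]1(O[Si](CC)(CC)CC)C(=O)C(C(C)C)=C(CC(O)[C@@H]2C)[C@@]1(C)O[Si](CC)(CC)CC
F3 | step 8 | hydroxy 1,2-dione | O=C1C(=O)C(C(C)C)=C(C)[C@@]1(C)O
F4 | step 8 | hydroxymethylene ketone | O=C1CC[C@@H]([C@@H](C)C(=O)SCC)/C1=C/O
F5 | step 8 | (E)-enol triflate | O=C1CC[C@@H]([C@@H](C)C(=O)SCC)/C1=C\OS(=O)(=O)C(F)(F)F
F6 | step 8 | trans-diol | O=C1CC[C@@H]([C@@H](C)C(=O)SCC)/C1=C\[C@@]1(O)C(=O)C(C(C)C)=C(C)[C@@]1(C)O
F7 | step 12 | C3,C16-diol | OC[C@@]1(O)CC[C@@H]2/C1=C\[C@@]1(O[Si](CC)(CC)CC)C(=O)C(C(C)C)=C(CC(=O)[C@@H]2C)[C@@]1(C)O[Si](CC)(CC)CC
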